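**Retrosynthetic overview**
1. Target ⇐ monoacetylation of a ring triol (cis-diol masked in the flask as a boronate) ⇐ desilylative Sonogashira union of a ring silyl-alkyne with a 2-bromo-1,4-diene side chain (allylation, then cross-metathesis).
2. The allylic carbinol that carries the acetate ⇐ hydroxyl-directed 1,3-anti reduction of a 4,5-dihydroxy-6-methoxy-3-alkynylcyclohex-2-enone.
3. Key disconnection: ring bond C3–C4 of that enone, made by a β-acyl vinyl anion (vinylchromium from a (Z)-β-iodo enone) adding to an α-hydroxy aldehyde; the ynone β-carbon and the aldehyde carbon are both acceptor carbons in normal polarity.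
4. (Z)-β-Iodo enone ⇐ HI across a silyl diynone ⇐ lithium (trimethylsilyl)butadiynide + O-methylated methyl 3,4-O-isopropylidene-L-threonate, which supplies the OMe carbon and the adjacent OH carbon.
5. Ring order: the cyclohexene is the only carbocycle and is closed in step 5; the dioxolane and dioxaborolane rings are temporary.

Assumption: methyl 3,4-O-isopropylidene-L-threonate (catalogue compound, also two steps from L-ascorbic acid) counts as a commercial starting material.

**Route**

Step 1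
Reactants: 1 methyl 3,4-O-isopropylidene-L-threonate
Product: 2 methyl (2R)-2-[(4S)-2,2-dimethyl-1,3-dioxolan-4-yl]-2-methoxyacetate
Conditions: MeI (5 equiv), Ag2O (1.5 equiv), MeCN, 40 °C, dark
Reagents that add atoms: iodomethane, CI
Why: Purdie methylation (silver-oxide-assisted Williamson etherification) of the α-hydroxy ester runs without strong base, so the α-stereocentre (the future OMe carbon) and the acetonide are kept.

Step 2
Reactants: 2 methyl (2R)-2-[(4S)-2,2-dimethyl-1,3-dioxolan-4-yl]-2-methoxyacetate; 3 1,4-bis(trimethylsilyl)buta-1,3-diyne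
Product: 5 (1R)-1-[(4S)-2,2-dimethyl-1,3-dioxolan-4-yl]-1-methoxy-6-(trimethylsilyl)hexa-3,5-diyn-2-one, via lithium diynide 4 (not isolated)
Conditions: 3 (1.2 equiv), MeLi·LiBr (1.2 equiv), THF, −78 °C to rt, 3 h; then 2, −78 °C, 1 h; aq NH4Cl at −78 °C
Reagents that add atoms: none
Why: Mono-desilylation of 3 with MeLi gives the lithium diynide, and its acyl substitution on the α-methoxy ester (acetylide acylation) stops at the chelated tetrahedral intermediate until the cold quench, giving the ynone with both stereocentres untouched.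

Step 3
Reactants: 5 (1R)-1-[(4S)-2,2-dimethyl-1,3-dioxolan-4-yl]-1-methoxy-6-(trimethylsilyl)hexa-3,5-diyn-2-one
Product: 7 (2S,3R,5Z)-1,2-dihydroxy-6-iodo-3-methoxy-8-(trimethylsilyl)oct-5-en-7-yn-4-one, via iodoenone acetonide 6 (not isolated)
Conditions: NaI (2 equiv), AcOH, rt, 2 h; then H2O (AcOH/H2O 4:1), 40 °C, 3 h
Reagents that add atoms: sodium iodide, [Na+].[I-]
Why: Conjugate hydroiodination of the ynone (iodide attacks the β-carbon, the silyl group shielding the distal alkyne, and anti protonation gives the Z isomer with iodine cis to the carbonyl) is followed in the same flask by acid hydrolysis of the terminal acetonide.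

Step 4
Reactants: 7 (2S,3R,5Z)-1,2-dihydroxy-6-iodo-3-methoxy-8-(trimethylsilyl)oct-5-en-7-yn-4-one
Product: 8 (2R,3R,5Z)-2-hydroxy-6-iodo-3-methoxy-4-oxo-8-(trimethylsilyl)oct-5-en-7-ynal
Conditions: TEMPO (0.2 equiv), PhI(OAc)2 (1.1 equiv), dry CH2Cl2, 0 °C to rt; used crude
Reagents that add atoms: none
Why: Oxoammonium oxidation (TEMPO/PhI(OAc)2) takes the primary hydroxyl in preference to the secondary one and stops at the aldehyde when water is absent, leaving the vinyl iodide, enone and silyl alkyne intact.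

Step 5 (key step)
Reactants: 8 (2R,3R,5Z)-2-hydroxy-6-iodo-3-methoxy-4-oxo-8-(trimethylsilyl)oct-5-en-7-ynal
Product: 9 (4S,5S,6R)-4,5-dihydroxy-6-methoxy-3-[(trimethylsilyl)ethynyl]cyclohex-2-en-1-one
Conditions: CrCl2 (6 equiv), NiCl2 (2 mol%), degassed DMF, rt, 0.005 M, slow addition of 8; aq NH4Cl
Reagents that add atoms: none
Why: In this intramolecular Nozaki–Hiyama–Kishi reaction the enone β-carbon, normally an acceptor, becomes a vinylchromium donor (a β-acyl vinyl anion, homoenolate-type synthon) that adds to the aldehyde carbon and closes the six-membered ring, and the new C4 carbinol is expected cis to the C5 hydroxyl because the C5–O bond lies anti to the forming bond (Felkin–Anh) while the chromium-bound aldehyde oxygen turns pseudo-axial to avoid A(1,2) strain with the alkynyl group.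

Step 6
Reactants: 9 (4S,5S,6R)-4,5-dihydroxy-6-methoxy-3-[(trimethylsilyl)ethynyl]cyclohex-2-en-1-one
Product: 10 (1S,2S,3S,4S)-3-methoxy-6-[(trimethylsilyl)ethynyl]cyclohex-5-ene-1,2,4-triol
Conditions: Me4NBH(OAc)3 (5 equiv), MeCN/AcOH 1:1, −30 °C
Reagents that add atoms: none
Why: In this Evans–Saksena hydroxyl-directed reduction the C5 hydroxyl (β to the ketone) binds boron and delivers hydride to its own face of the carbonyl, giving the 1,3-anti diol, so the new carbinol is cis to the neighbouring OMe, and the 1,2-reduction spares the enyne.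

Step 7
Reactants: 11 2,3-dibromopropene; 12 vinylmagnesium bromide (CH2=CHMgBr, 1 M in THF)
Product: 13 2-bromopenta-1,4-diene
Conditions: CuI (5 mol%), THF, −10 °C to rt
Reagents that add atoms: none
Why: Copper-catalysed allylic substitution by the vinyl Grignard reagent displaces only the allylic bromide, since the vinylic C–Br bond is inert under these conditions.

Step 8
Reactants: 13 2-bromopenta-1,4-diene; 14 2-methylbut-3-en-2-ol
Product: 15 (3E)-6-bromo-2-methylhepta-3,6-dien-2-ol
Conditions: second-generation Grubbs catalyst RuCl2(H2IMes)(PCy3)(=CHPh) (3 mol%), 14 (5 equiv), CH2Cl2, 40 °C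
Reagents that add atoms: none
Why: Olefin cross-metathesis between the allyl terminus and the hindered tertiary allylic alcohol is E-selective, loses ethene and does not engage the 2-bromoalkene.

Step 9
Reactants: 10 (1S,2S,3S,4S)-3-methoxy-6-[(trimethylsilyl)ethynyl]cyclohex-5-ene-1,2,4-triol; 15 (3E)-6-bromo-2-methylhepta-3,6-dien-2-ol
Product: 17 (1S,2S,3S,4S)-6-[(5E)-7-hydroxy-7-methyl-3-methylideneoct-5-en-1-yn-1-yl]-3-methoxycyclohex-5-ene-1,2,4-triol, via terminal alkyne 16 (not isolated)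
Conditions: 15 (1.5 equiv), CsF (2 equiv), Pd(PPh3)4 (5 mol%), CuI (10 mol%), Et3N/THF/H2O 10:10:1, degassed, 45 °C
Reagents that add atoms: none
Why: Fluoride-triggered desilylation releases the terminal alkyne slowly for a Sonogashira coupling with the vinyl bromide, which tolerates the free hydroxyls and touches no stereocentre.

Step 10
Reactants: 17 (1S,2S,3S,4S)-6-[(5E)-7-hydroxy-7-methyl-3-methylideneoct-5-en-1-yn-1-yl]-3-methoxycyclohex-5-ene-1,2,4-triol
Product: 20 (1S,4S,5S,6R)-4,5-dihydroxy-3-[(5E)-7-hydroxy-7-methyl-3-methylideneoct-5-en-1-yn-1-yl]-6-methoxycyclohex-2-en-1-yl acetate, via phenylboronate 18 (not isolated), via acetylated phenylboronate 19 (not isolated)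
Conditions: PhB(OH)2 (1.05 equiv), pyridine, 4 Å MS, rt; Ac2O (1.3 equiv), 0 °C; then pinacol, MeOH, rt
Reagents that add atoms: acetic anhydride, CC(=O)OC(C)=O
Why: The cis-1,2-diol is masked in the flask as its cyclic phenylboronate so that esterification (acylation) takes only the remaining secondary allylic hydroxyl, the tertiary alcohol being too hindered, and transesterification with pinacol then frees the diol.

**Compound list**
1 | methyl 3,4-O-isopropylidene-L-threonate [methyl (2R)-2-[(4S)-2,2-dimethyl-1,3-dioxolan-4-yl]-2-hydroxyacetate] | COC(=O)[C@H](O)[C@@H]1COC(C)(C)O1 | starting material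
2 | methyl (2R)-2-[(4S)-2,2-dimethyl-1,3-dioxolan-4-yl]-2-methoxyacetate | COC(=O)[C@H](OC)[C@@H]1COC(C)(C)O1 | intermediate
3 | 1,4-bis(trimethylsilyl)buta-1,3-diyne | C[Si](C)(C)C#CC#C[Si](C)(C)C | starting material
4 | lithium 4-(trimethylsilyl)buta-1,3-diyn-1-ide | [Li]C#CC#C[Si](C)(C)C | intermediate
5 | (1R)-1-[(4S)-2,2-dimethyl-1,3-dioxolan-4-yl]-1-methoxy-6-(trimethylsilyl)hexa-3,5-diyn-2-one | C[Si](C)(C)C#CC#CC(=O)[C@H](OC)[C@@H]1COC(C)(C)O1 | intermediate
6 | (1R,3Z)-1-[(4S)-2,2-dimethyl-1,3-dioxolan-4-yl]-4-iodo-1-methoxy-6-(trimethylsilyl)hex-3-en-5-yn-2-one | C[Si](C)(C)C#C/C(I)=C/C(=O)[C@H](OC)[C@@H]1COC(C)(C)O1 | intermediate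
7 | (2S,3R,5Z)-1,2-dihydroxy-6-iodo-3-methoxy-8-(trimethylsilyl)oct-5-en-7-yn-4-one | C[Si](C)(C)C#C/C(I)=C/C(=O)[C@H](OC)[C@@H](O)CO | intermediate
8 | (2R,3R,5Z)-2-hydroxy-6-iodo-3-methoxy-4-oxo-8-(trimethylsilyl)oct-5-en-7-ynal | C[Si](C)(C)C#C/C(I)=C/C(=O)[C@H](OC)[C@@H](O)C=O | intermediate
9 | (4S,5S,6R)-4,5-dihydroxy-6-methoxy-3-[(trimethylsilyl)ethynyl]cyclohex-2-en-1-one (4-OH and 5-OH cis, 6-OMe trans to 5-OH) | C[Si](C)(C)C#CC1=CC(=O)[C@H](OC)[C@@H](O)[C@H]1O | intermediate
10 | (1S,2S,3S,4S)-3-methoxy-6-[(trimethylsilyl)ethynyl]cyclohex-5-ene-1,2,4-triol (1-OH/2-OH cis, 3-OMe/4-OH cis, 2-OH/3-OMe trans) | C[Si](C)(C)C#CC1=C[C@H](O)[C@H](OC)[C@@H](O)[C@H]1O | intermediate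
11 | 2,3-dibromopropene | C=C(Br)CBr | starting material
12 | vinylmagnesium bromide | C=C[Mg]Br | starting material
13 | 2-bromopenta-1,4-diene | C=CCC(Br)=C | intermediate
14 | 2-methylbut-3-en-2-ol | CC(C)(O)C=C | starting material
15 | (3E)-6-bromo-2-methylhepta-3,6-dien-2-ol | C=C(Br)C/C=C/C(C)(C)O | intermediate
16 | (1S,2S,3S,4S)-6-ethynyl-3-methoxycyclohex-5-ene-1,2,4-triol | C#CC1=C[C@H](O)[C@H](OC)[C@@H](O)[C@H]1O | intermediate
17 | (1S,2S,3S,4S)-6-[(5E)-7-hydroxy-7-methyl-3-methylideneoct-5-en-1-yn-1-yl]-3-methoxycyclohex-5-ene-1,2,4-triol | C=C(C#CC1=C[C@H](O)[C@H](OC)[C@@H](O)[C@H]1O)C/C=C/C(C)(C)O | intermediate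
18 | cyclic phenylboronate across the cis-1,2-diol of 17 (2-phenyl-1,3,2-dioxaborolane fused at C1/C2, all stereocentres as in 17) | C=C(C#CC1=C[C@H](O)[C@H](OC)[C@@H](OB(c3ccccc3)O2)[C@H]12)C/C=C/C(C)(C)O | intermediate
19 | 4-O-acetate of boronate 18 (all stereocentres as in 17) | C=C(C#CC1=C[C@H](OC(C)=O)[C@H](OC)[C@@H](OB(c3ccccc3)O2)[C@H]12)C/C=C/C(C)(C)O | intermediate
20 | (1S,4S,5S,6R)-4,5-dihydroxy-3-[(5E)-7-hydroxy-7-methyl-3-methylideneoct-5-en-1-yn-1-yl]-6-methoxycyclohex-2-en-1-yl acetate | C=C(C#CC1=C[C@H](OC(C)=O)[C@H](OC)[C@@H](O)[C@H]1O)C/C=C/C(C)(C)O | target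

**Step count and risks**
Total steps: 10. Longest linear sequence: 8 (steps 1–6, 9, 10); steps 7–8 make the side chain.

Three steps most likely to fail:

Step 5 (ring closure). The vinylchromium addition has to set the C4 carbinol cis to C5-OH, and it runs on a free α-hydroxy aldehyde that self-associates and carries a β-hydroxyl able to add to the iodoenone; the preceding oxidation (step 4) shares this weakness. The fallback sets out from 7 and protects before oxidising. TESOTf and 2,6-lutidine give (2S,3R,5Z)-6-iodo-3-methoxy-1,2-bis[(triethylsilyl)oxy]-8-(trimethylsilyl)oct-5-en-7-yn-4-one F2. Swern conditions (oxalyl chloride, DMSO, Et3N, −78 to −20 °C) oxidise only the primary silyl ether and give the monomeric α-silyloxy aldehyde (2R,3R,5Z)-6-iodo-3-methoxy-4-oxo-2-[(triethylsilyl)oxy]-8-(trimethylsilyl)oct-5-en-7-ynal F3. CrCl2/NiCl2 in DMF then closes the ring under non-chelating Felkin control to (4S,5S,6R)-4-hydroxy-6-methoxy-5-[(triethylsilyl)oxy]-3-[(trimethylsilyl)ethynyl]cyclohex-2-en-1-one F4, and AcOH/THF/H2O removes the silyl group; the route is rejoined at 9.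

Step 6 (directed reduction). Hydride delivery from the C5 hydroxyl needs the diaxial half-chair, and ordinary axial attack would give the C1 epimer. The fallback sets out from 9 and uses that epimer on purpose. NaBH4/CeCl3·7H2O in MeOH at −78 °C gives (1S,2S,3S,4R)-3-methoxy-6-[(trimethylsilyl)ethynyl]cyclohex-5-ene-1,2,4-triol F5. The conditions of step 9 with 15 pass through (1S,2S,3S,4R)-6-ethynyl-3-methoxycyclohex-5-ene-1,2,4-triol F6 (not isolated) to (1S,2S,3S,4R)-6-[(5E)-7-hydroxy-7-methyl-3-methylideneoct-5-en-1-yn-1-yl]-3-methoxycyclohex-5-ene-1,2,4-triol F7. PhB(OH)2 gives the cyclic phenylboronate of the 4-epimer F8, and a Mitsunobu reaction (PPh3, DIAD, AcOH) installs the acetate with inversion; the route is rejoined at 19, and pinacol then gives 20.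

Step 2 (ynone from the ester). Over-addition of the diynide, or epimerisation of the α-methoxy centre on work-up, would erode the material. The fallback sets out from 2: MeNH(OMe)·HCl and i-PrMgCl in THF at −20 °C give the Weinreb amide (2R)-2-[(4S)-2,2-dimethyl-1,3-dioxolan-4-yl]-N,2-dimethoxy-N-methylacetamide F1, which takes up exactly one equivalent of lithium diynide 4 at −78 °C; the route is rejoined at 5.

**Further compounds**
F1 | step 2 | (2R)-2-[(4S)-2,2-dimethyl-1,3-dioxolan-4-yl]-N,2-dimethoxy-N-methylacetamide | CON(C)C(=O)[C@H](OC)[C@@H]1COC(C)(C)O1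
F2 | step 5 | (2S,3R,5Z)-6-iodo-3-methoxy-1,2-bis[(triethylsilyl)oxy]-8-(trimethylsilyl)oct-5-en-7-yn-4-one | C[Si](C)(C)C#C/C(I)=C/C(=O)[C@H](OC)[C@@H](O[Si](CC)(CC)CC)CO[Si](CC)(CC)CC
F3 | step 5 | (2R,3R,5Z)-6-iodo-3-methoxy-4-oxo-2-[(triethylsilyl)oxy]-8-(trimethylsilyl)oct-5-en-7-ynal | C[Si](C)(C)C#C/C(I)=C/C(=O)[C@H](OC)[C@@H](O[Si](CC)(CC)CC)C=O
F4 | step 5 | (4S,5S,6R)-4-hydroxy-6-methoxy-5-[(triethylsilyl)oxy]-3-[(trimethylsilyl)ethynyl]cyclohex-2-en-1-one | C[Si](C)(C)C#CC1=CC(=O)[C@H](OC)[C@@H](O[Si](CC)(CC)CC)[C@H]1O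
F5 | step 6 | (1S,2S,3S,4R)-3-methoxy-6-[(trimethylsilyl)ethynyl]cyclohex-5-ene-1,2,4-triol | C[Si](C)(C)C#CC1=C[C@@H](O)[C@H](OC)[C@@H](O)[C@H]1O
F6 | step 6 | (1S,2S,3S,4R)-6-ethynyl-3-methoxycyclohex-5-ene-1,2,4-triol | C#CC1=C[C@@H](O)[C@H](OC)[C@@H](O)[C@H]1O
F7 | step 6 | (1S,2S,3S,4R)-6-[(5E)-7-hydroxy-7-methyl-3-methylideneoct-5-en-1-yn-1-yl]-3-methoxycyclohex-5-ene-1,2,4-triol | C=C(C#CC1=C[C@@H](O)[C@H](OC)[C@@H](O)[C@H]1O)C/C=C/C(C)(C)O
F8 | step 6 | cyclic phenylboronate across the cis-1,2-diol of F7 | C=C(C#CC1=C[C@@H](O)[C@H](OC)[C@@H](OB(c3ccccc3)O2)[C@H]12)C/C=C/C(C)(C)O
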